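**Plan**

- Retrosynthesis: the C7'=C8' alkene of the ring B side chain is cut first (olefination of an aldehyde kept as a dioxolane). Ring A is then cut at C1–C2 and C5–C6, then the C7–C1 bond (acetylide plus Weinreb amide), and last the C8–O4' ether (lactate plus syringaldehyde).
- Enabling feature: ring A is a benzene ring with methoxy groups on the adjacent carbons C3 and C4 and its only carbon substituent (C7) on C1. C2–C5 with the two methoxy groups therefore map onto 2,3-dimethoxybuta-1,3-diene, and C1/C6 onto a terminal alkyne.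
- Forward: ring B is bought as syringaldehyde. The chain is joined at C8–O, then at C7–alkyne. Ring A, the only ring made, is closed around the finished C7/C8 diad by a cobalt-catalysed [4+2] reaction and DDQ; the cinnamyl alcohol is completed last.
- Stereochemistry: C8 (S) comes from methyl (R)-lactate by Mitsunobu inversion. C7 (R, erythro) comes from catalyst-controlled transfer hydrogenation of an ynone. The E alkene comes from the Horner–Wadsworth–Emmons reaction.

Key step: step 7

Assumption: 2,3-dimethoxybuta-1,3-diene (10) is used as the purchased diene, distilled from K2CO3 before use.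

**Route**

Step 1
Reactants: 1 syringaldehyde; 2 methyl (R)-lactate
Product: 3 methyl (2S)-2-(4-formyl-2,6-dimethoxyphenoxy)propanoate
Conditions: PPh3, DIAD, THF, 0 °C to rt
Reagents that add atoms: none
Why: Mitsunobu etherification, in which the acidic para-formyl phenol displaces the activated lactate oxygen by SN2 with inversion, so that the (R)-carbinol becomes the (S)-aryl ether that is C8 of the target.

Step 2
Reactants: 3 methyl (2S)-2-(4-formyl-2,6-dimethoxyphenoxy)propanoate
Product: 4 methyl (2S)-2-[4-(1,3-dioxolan-2-yl)-2,6-dimethoxyphenoxy]propanoate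
Conditions: Me3SiOCH2CH2OSiMe3, Me3SiOTf (cat.), CH2Cl2, −78 to −20 °C, pyridine quench
Reagents that add atoms: 1,2-bis(trimethylsilyloxy)ethane, C[Si](C)(C)OCCO[Si](C)(C)C
Why: Noyori acetalisation under aprotic conditions masks the aldehyde for the organometallic and hydride steps and should leave the ester and the α-stereocentre untouched.

Step 3
Reactants: 4 methyl (2S)-2-[4-(1,3-dioxolan-2-yl)-2,6-dimethoxyphenoxy]propanoate
Product: 5 (2S)-2-[4-(1,3-dioxolan-2-yl)-2,6-dimethoxyphenoxy]-N-methoxy-N-methylpropanamide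
Conditions: MeNH(OMe)·HCl, i-PrMgCl, THF, −20 to 0 °C
Reagents that add atoms: N,O-dimethylhydroxylamine hydrochloride, CNOC.Cl
Why: Weinreb amide formation by aminolysis of the methyl ester with the chloromagnesium amide at low temperature, conditions under which α-alkoxy esters are expected to keep their configuration.

Step 4
Reactants: 5 (2S)-2-[4-(1,3-dioxolan-2-yl)-2,6-dimethoxyphenoxy]-N-methoxy-N-methylpropanamide
Product: 6 (4S)-4-[4-(1,3-dioxolan-2-yl)-2,6-dimethoxyphenoxy]-1-(trimethylsilyl)pent-1-yn-3-one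
Conditions: Me3SiC≡CH, n-BuLi, THF, −78 °C; then 5, −78 to 0 °C
Reagents that add atoms: ethynyltrimethylsilane, C#C[Si](C)(C)C
Why: Weinreb ketone synthesis, in which the chelated tetrahedral adduct persists until work-up so that only one acetylide adds, while the silyl cap shields the ynone from conjugate addition.

Step 5
Reactants: 6 (4S)-4-[4-(1,3-dioxolan-2-yl)-2,6-dimethoxyphenoxy]-1-(trimethylsilyl)pent-1-yn-3-one
Product: 8 (3R,4S)-4-[4-(1,3-dioxolan-2-yl)-2,6-dimethoxyphenoxy]pent-1-yn-3-ol, via C-silylated propargylic alcohol 7 (not isolated)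
Conditions: Ru[(S,S)-TsNCH(Ph)CH(Ph)NH](p-cymene) (2 mol %), i-PrOH, rt; then K2CO3 (0.3 equiv), MeOH, rt
Reagents that add atoms: none
Why: Noyori asymmetric transfer hydrogenation of an alkynyl ketone under base-free conditions, in which the (S,S)-catalyst adds hydride in the sense that gives (S)-carbinols from simple alkyl alkynyl ketones and here, because the aryloxy-bearing branch outranks the alkynyl group, gives 3R (erythro) under catalyst control over the resident C4 centre, followed by methoxide-mediated protodesilylation of the alkyne.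

Step 6
Reactants: 8 (3R,4S)-4-[4-(1,3-dioxolan-2-yl)-2,6-dimethoxyphenoxy]pent-1-yn-3-ol
Product: 9 (3R,4S)-3-(tert-butyldimethylsilyloxy)-4-[4-(1,3-dioxolan-2-yl)-2,6-dimethoxyphenoxy]pent-1-yne
Conditions: TBSCl, imidazole, DMAP (cat.), DMF, rt to 40 °C
Reagents that add atoms: tert-butyldimethylsilyl chloride, CC(C)(C)[Si](C)(C)Cl
Why: Corey silylation of the secondary alcohol with the silyl chloride (not the triflate, which could open the dioxolane) gives an ether that blocks oxidation at C7 in the next step.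

Step 7
Reactants: 9 (3R,4S)-3-(tert-butyldimethylsilyloxy)-4-[4-(1,3-dioxolan-2-yl)-2,6-dimethoxyphenoxy]pent-1-yne; 10 2,3-dimethoxybuta-1,3-diene
Product: 12 2-(4-{[(1R,2S)-1-(tert-butyldimethylsilyloxy)-1-(3,4-dimethoxyphenyl)propan-2-yl]oxy}-3,5-dimethoxyphenyl)-1,3-dioxolane, via cyclohexa-1,4-diene adduct 11 (not isolated)
Conditions: CoBr2(Ph2PCH2CH2PPh2) (10 mol %), Zn powder (20 mol %), ZnI2 (20 mol %), 10 (3 equiv), CH2Cl2, rt; filtration through basic alumina; then DDQ (1.05 equiv), toluene, 0 °C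
Reagents that add atoms: none
Why: Zinc reduces the divalent cobalt precatalyst to monovalent cobalt and ZnI2 removes bromide, so that the metal binds the alkyne of 9 and the s-cis diene 10, couples them oxidatively to a trivalent cobaltacycle and releases the cyclohexa-1,4-diene 11 by reductive elimination. Ring A thus closes in a metal-templated formal [4+2] mode that forms C1–C2 and C5–C6 (alkyne carbons become C1 and C6, diene carbons C2–C5); the closest known reaction type is the cobalt-catalysed neutral Diels–Alder reaction of unactivated terminal alkynes with 2,3-disubstituted butadienes followed by DDQ dehydrogenation. DDQ then takes hydride from a doubly allylic CH2 of 11 and the cation loses a proton to give the 3,4-dimethoxyphenyl ring. No stereocentre is created, and C7 and C8 are spectators that carry no acidic hydrogen in this neutral medium. The step needs chemoselectivity: the alkyne is the only unsaturated partner in 9, the symmetrical diene removes any regiochemical question, and its excess should suppress alkyne trimerisation. DDQ is held near one equivalent at 0 °C so that the aromatisation-driven dienyl CH2 reacts ahead of the benzylic silyl ether CH and the acetal CH.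

Step 8
Reactants: 12 2-(4-{[(1R,2S)-1-(tert-butyldimethylsilyloxy)-1-(3,4-dimethoxyphenyl)propan-2-yl]oxy}-3,5-dimethoxyphenyl)-1,3-dioxolane
Product: 13 4-{[(1R,2S)-1-(tert-butyldimethylsilyloxy)-1-(3,4-dimethoxyphenyl)propan-2-yl]oxy}-3,5-dimethoxybenzaldehyde
Conditions: pyridinium p-toluenesulfonate (cat.), THF/H2O (4:1), 40 °C
Reagents that add atoms: water, O
Why: Acid-catalysed acetal hydrolysis, which the electron-rich ring B accelerates through a stabilised oxocarbenium ion, so that a weak acid suffices and the secondary silyl ether and the C7 configuration should be preserved.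

Step 9
Reactants: 13 4-{[(1R,2S)-1-(tert-butyldimethylsilyloxy)-1-(3,4-dimethoxyphenyl)propan-2-yl]oxy}-3,5-dimethoxybenzaldehyde
Product: 14 ethyl (2E)-3-(4-{[(1R,2S)-1-(tert-butyldimethylsilyloxy)-1-(3,4-dimethoxyphenyl)propan-2-yl]oxy}-3,5-dimethoxyphenyl)prop-2-enoate
Conditions: (EtO)2P(O)CH2CO2Et, NaH, THF, 0 °C to rt
Reagents that add atoms: triethyl phosphonoacetate, CCOC(=O)CP(=O)(OCC)OCC
Why: Horner–Wadsworth–Emmons olefination of an aromatic aldehyde with a stabilised phosphonate anion, which is expected to give the E enoate.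

Step 10
Reactants: 14 ethyl (2E)-3-(4-{[(1R,2S)-1-(tert-butyldimethylsilyloxy)-1-(3,4-dimethoxyphenyl)propan-2-yl]oxy}-3,5-dimethoxyphenyl)prop-2-enoate
Product: 15 (2E)-3-(4-{[(1R,2S)-1-(tert-butyldimethylsilyloxy)-1-(3,4-dimethoxyphenyl)propan-2-yl]oxy}-3,5-dimethoxyphenyl)prop-2-en-1-ol
Conditions: i-Bu2AlH (2.5 equiv), CH2Cl2, −78 °C
Reagents that add atoms: none
Why: 1,2-Reduction of the α,β-unsaturated ester by i-Bu2AlH at low temperature should give the allylic alcohol without touching the alkene geometry, the aryl ethers or the silyl ether.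

Step 11
Reactants: 15 (2E)-3-(4-{[(1R,2S)-1-(tert-butyldimethylsilyloxy)-1-(3,4-dimethoxyphenyl)propan-2-yl]oxy}-3,5-dimethoxyphenyl)prop-2-en-1-ol
Product: 16 (1R,2S)-1-(3,4-dimethoxyphenyl)-2-{4-[(1E)-3-hydroxyprop-1-en-1-yl]-2,6-dimethoxyphenoxy}propan-1-ol (target, erythro)
Conditions: Bu4NF, THF, 0 °C to rt
Reagents that add atoms: none
Why: Fluoride-mediated cleavage of the Si–O bond under non-acidic conditions frees the C7 hydroxyl without ionising the electron-rich benzylic position.

**Compound list**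

1 | syringaldehyde (4-hydroxy-3,5-dimethoxybenzaldehyde) | COc1cc(C=O)cc(OC)c1O | starting material
2 | methyl (R)-lactate | C[C@@H](O)C(=O)OC | starting material
3 | methyl (2S)-2-(4-formyl-2,6-dimethoxyphenoxy)propanoate | COC(=O)[C@H](C)Oc1c(OC)cc(C=O)cc1OC | intermediate
4 | methyl (2S)-2-[4-(1,3-dioxolan-2-yl)-2,6-dimethoxyphenoxy]propanoate | COC(=O)[C@H](C)Oc1c(OC)cc(C2OCCO2)cc1OC | intermediate
5 | (2S)-2-[4-(1,3-dioxolan-2-yl)-2,6-dimethoxyphenoxy]-N-methoxy-N-methylpropanamide | CON(C)C(=O)[C@H](C)Oc1c(OC)cc(C2OCCO2)cc1OC | intermediate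
6 | (4S)-4-[4-(1,3-dioxolan-2-yl)-2,6-dimethoxyphenoxy]-1-(trimethylsilyl)pent-1-yn-3-one | C[Si](C)(C)C#CC(=O)[C@H](C)Oc1c(OC)cc(C2OCCO2)cc1OC | intermediate
7 | (3R,4S)-4-[4-(1,3-dioxolan-2-yl)-2,6-dimethoxyphenoxy]-1-(trimethylsilyl)pent-1-yn-3-ol (not isolated) | C[Si](C)(C)C#C[C@@H](O)[C@H](C)Oc1c(OC)cc(C2OCCO2)cc1OC | intermediate
8 | (3R,4S)-4-[4-(1,3-dioxolan-2-yl)-2,6-dimethoxyphenoxy]pent-1-yn-3-ol | C#C[C@@H](O)[C@H](C)Oc1c(OC)cc(C2OCCO2)cc1OC | intermediate
9 | (3R,4S)-3-(tert-butyldimethylsilyloxy)-4-[4-(1,3-dioxolan-2-yl)-2,6-dimethoxyphenoxy]pent-1-yne | C#C[C@@H](O[Si](C)(C)C(C)(C)C)[C@H](C)Oc1c(OC)cc(C2OCCO2)cc1OC | intermediate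
10 | 2,3-dimethoxybuta-1,3-diene | C=C(OC)C(OC)=C | starting material
11 | 1-{(1R,2S)-1-(tert-butyldimethylsilyloxy)-2-[4-(1,3-dioxolan-2-yl)-2,6-dimethoxyphenoxy]propyl}-4,5-dimethoxycyclohexa-1,4-diene (not isolated) | COC1=C(OC)CC(=CC1)[C@@H](O[Si](C)(C)C(C)(C)C)[C@H](C)Oc1c(OC)cc(C2OCCO2)cc1OC | intermediate
12 | 2-(4-{[(1R,2S)-1-(tert-butyldimethylsilyloxy)-1-(3,4-dimethoxyphenyl)propan-2-yl]oxy}-3,5-dimethoxyphenyl)-1,3-dioxolane | COc1ccc([C@@H](O[Si](C)(C)C(C)(C)C)[C@H](C)Oc2c(OC)cc(C3OCCO3)cc2OC)cc1OC | intermediate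
13 | 4-{[(1R,2S)-1-(tert-butyldimethylsilyloxy)-1-(3,4-dimethoxyphenyl)propan-2-yl]oxy}-3,5-dimethoxybenzaldehyde | COc1ccc([C@@H](O[Si](C)(C)C(C)(C)C)[C@H](C)Oc2c(OC)cc(C=O)cc2OC)cc1OC | intermediate
14 | ethyl (2E)-3-(4-{[(1R,2S)-1-(tert-butyldimethylsilyloxy)-1-(3,4-dimethoxyphenyl)propan-2-yl]oxy}-3,5-dimethoxyphenyl)prop-2-enoate | COc1ccc([C@@H](O[Si](C)(C)C(C)(C)C)[C@H](C)Oc2c(OC)cc(/C=C/C(=O)OCC)cc2OC)cc1OC | intermediate
15 | (2E)-3-(4-{[(1R,2S)-1-(tert-butyldimethylsilyloxy)-1-(3,4-dimethoxyphenyl)propan-2-yl]oxy}-3,5-dimethoxyphenyl)prop-2-en-1-ol | COc1ccc([C@@H](O[Si](C)(C)C(C)(C)C)[C@H](C)Oc2c(OC)cc(/C=C/CO)cc2OC)cc1OC | intermediate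
16 | (1R,2S)-1-(3,4-dimethoxyphenyl)-2-{4-[(1E)-3-hydroxyprop-1-en-1-yl]-2,6-dimethoxyphenoxy}propan-1-ol | COc1ccc([C@@H](O)[C@H](C)Oc2c(OC)cc(/C=C/CO)cc2OC)cc1OC | target

**Count**

Total steps: 11. Longest linear sequence: 11 (steps 1 to 11 from syringaldehyde and methyl (R)-lactate; diene 10 enters at step 7).

**Steps most likely to fail**

1. Step 7. The hindered, oxygen-rich propargylic substrate may slow the cobalt cycle so that alkyne trimerisation competes. The Lewis-acidic zinc salt may degrade the electron-rich diene or the bis-enol ether 11 before oxidation. DDQ may over-oxidise at the benzylic or acetal CH. The fallback gives up building ring A and brings it in as an aryl nucleophile. It sets out from Weinreb amide 5: addition of 3,4-dimethoxyphenylmagnesium bromide in THF at 0 °C should give (2S)-1-(3,4-dimethoxyphenyl)-2-[4-(1,3-dioxolan-2-yl)-2,6-dimethoxyphenoxy]propan-1-one F1. Chelation-controlled reduction with Zn(BH4)2 in Et2O at low temperature (hydride on the face of the C8 hydrogen in the zinc chelate of the ketone and ether oxygens) should give the erythro alcohol (1R,2S)-1-(3,4-dimethoxyphenyl)-2-[4-(1,3-dioxolan-2-yl)-2,6-dimethoxyphenoxy]propan-1-ol F2. Silylation with TBSCl and imidazole in DMF comes back to the route at 12.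

2. Step 5. Catalyst control may be incomplete if the resident C4 centre opposes the (S,S)-catalyst, and the configurationally labile α-aryloxy ynone may epimerise during a slow reduction. The fallback replaces selective reduction by stereochemical correction. It sets out from ynone 6: fast Luche reduction (NaBH4, CeCl3·7H2O, MeOH, −78 °C) should give 7 together with its C3 epimer (3S,4S)-4-[4-(1,3-dioxolan-2-yl)-2,6-dimethoxyphenoxy]-1-(trimethylsilyl)pent-1-yn-3-ol F3, separable by chromatography. F3 is inverted by Mitsunobu esterification (4-nitrobenzoic acid, PPh3, DIAD, THF) to (3R,4S)-4-[4-(1,3-dioxolan-2-yl)-2,6-dimethoxyphenoxy]-1-(trimethylsilyl)pent-1-yn-3-yl 4-nitrobenzoate F4. K2CO3 in MeOH then removes the ester and the C-silyl group of F4, as it removes the C-silyl group of 7, so both streams come back to the route at 8.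

3. Step 1. The di-ortho-substituted phenol may react slowly in the redox condensation, giving low conversion and elimination of the activated lactate. The fallback replaces the Mitsunobu reaction by sulfonate displacement. It sets out from 2: Tf2O and 2,6-lutidine in CH2Cl2 at −78 °C should give methyl (2R)-2-{[(trifluoromethyl)sulfonyl]oxy}propanoate F5. The potassium phenoxide of 1 (K2CO3, MeCN, 0 °C to rt) displaces the triflate by SN2 with inversion and comes back to the route at 3.

**Further compounds**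

F1 | step 7 | (2S)-1-(3,4-dimethoxyphenyl)-2-[4-(1,3-dioxolan-2-yl)-2,6-dimethoxyphenoxy]propan-1-one | COc1ccc(C(=O)[C@H](C)Oc2c(OC)cc(C3OCCO3)cc2OC)cc1OC
F2 | step 7 | (1R,2S)-1-(3,4-dimethoxyphenyl)-2-[4-(1,3-dioxolan-2-yl)-2,6-dimethoxyphenoxy]propan-1-ol | COc1ccc([C@@H](O)[C@H](C)Oc2c(OC)cc(C3OCCO3)cc2OC)cc1OC
F3 | step 5 | (3S,4S)-4-[4-(1,3-dioxolan-2-yl)-2,6-dimethoxyphenoxy]-1-(trimethylsilyl)pent-1-yn-3-ol | C[Si](C)(C)C#C[C@H](O)[C@H](C)Oc1c(OC)cc(C2OCCO2)cc1OC
F4 | step 5 | (3R,4S)-4-[4-(1,3-dioxolan-2-yl)-2,6-dimethoxyphenoxy]-1-(trimethylsilyl)pent-1-yn-3-yl 4-nitrobenzoate | C[Si](C)(C)C#C[C@@H](OC(=O)c1ccc(cc1)[N+](=O)[O-])[C@H](C)Oc1c(OC)cc(C2OCCO2)cc1OC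
F5 | step 1 | methyl (2R)-2-{[(trifluoromethyl)sulfonyl]oxy}propanoate | C[C@@H](OS(=O)(=O)C(F)(F)F)C(=O)OC
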